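**Plan**

- Retrosynthesis: the ring B formyl C–C bond and the ring A isobutyryl C–C bond are cut last (electrophilic substitutions). Ring B is then cut at C1′–C6′ and C4′–C5′ into siloxy diene 13 and methoxy ynone 18, the two saturated ring carbons of the diene leaving as ethene. The diene is cut at the CH2–cyclohexenone bond into benzylic bromide 7 and vinylogous ester 9.
- Enabling feature: ring B (C1′ bears the CH2 bridge, C3′ the CHO, C5′ the isovaleryl group) has oxygen on C2′, C4′ and C6′. C1′–C4′ map onto a 1-alkoxy-3-siloxycyclohexa-1,3-diene (C1′ = nucleophilic terminus carrying the ring A benzyl group, C2′–O = siloxy, C4′–O = alkoxy) and C5′–C6′ onto a 3-alkoxy ynone.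
- Forward: ring A comes intact from 2-methylbenzene-1,3,5-triol (steps 1–5) and is joined to the cyclohexenone by enolate alkylation (step 7). Ring B arises in step 11, its ethers and the ring A benzyl ethers come off in steps 12–13, ring A is acylated (step 14) and ring B formylated (step 15).
- Protecting groups: each ether flanking the ring B ketone leaves by its own mechanism (C6′ methyl by chelation-assisted iodide attack, C4′ isopropyl and the benzyl groups by BCl3), while the ring A methyl ether, which has no carbonyl neighbour at that stage, stays.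
- Stereochemistry: the target has no stereocentre; the racemic centres of 11, 17 and 19 are destroyed in later steps.

Key step: step 11

Remark on the chemistry: a methyl ynol ether is assumed instead of an ethyl one because it cannot lose ethene by a retro-ene reaction at the cycloaddition temperature. An isopropyl vinylogous ester (made in step 6) is assumed because two primary alkyl ethers flanking one ketone cannot both be removed by chelation-assisted BCl3 cleavage.

**Route**

Step 1
Reactants: 1 2-methylbenzene-1,3,5-triol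
Product: 3 2,4,6-trihydroxy-3-methylbenzaldehyde, via aryl iminium chloride 2 (not isolated)
Conditions: POCl3, DMF, EtOAc, 0 °C → rt; then H2O, 50 °C
Reagents that add atoms: N,N-dimethylformamide CN(C)C=O; water O
Why: Vilsmeier–Haack formylation of the electron-rich triol at one of its two equivalent free ring positions should give the aryl iminium salt, which water hydrolyses to the aldehyde.

Step 2
Reactants: 3 2,4,6-trihydroxy-3-methylbenzaldehyde
Product: 4 2,6-dihydroxy-4-methoxy-3-methylbenzaldehyde
Conditions: Me2SO4 (1.0 equiv), K2CO3, acetone, rt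
Reagents that add atoms: dimethyl sulfate COS(=O)(=O)OC
Why: Williamson etherification with one equivalent of Me2SO4 should take the 4-hydroxyl, the only one not hydrogen-bonded to the formyl group and the most acidic, as is usual for 2,4,6-trihydroxyaryl carbonyl compounds.

Step 3
Reactants: 4 2,6-dihydroxy-4-methoxy-3-methylbenzaldehyde
Product: 5 2,6-bis(benzyloxy)-4-methoxy-3-methylbenzaldehyde
Conditions: BnBr, K2CO3, DMF, 70 °C
Reagents that add atoms: benzyl bromide BrCc1ccccc1
Why: Williamson etherification of both chelated ortho hydroxyls in hot DMF masks the acidic protons before the enolate chemistry.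

Step 4
Reactants: 5 2,6-bis(benzyloxy)-4-methoxy-3-methylbenzaldehyde
Product: 6 [2,6-bis(benzyloxy)-4-methoxy-3-methylphenyl]methanol
Conditions: NaBH4, MeOH–THF, 0 °C
Reagents that add atoms: none
Why: Borohydride reduction of the aryl aldehyde gives the benzylic alcohol and leaves the ethers untouched.

Step 5
Reactants: 6 [2,6-bis(benzyloxy)-4-methoxy-3-methylphenyl]methanol
Product: 7 1,3-bis(benzyloxy)-2-(bromomethyl)-5-methoxy-4-methylbenzene
Conditions: PBr3, pyridine (cat.), Et2O, −10 °C; crude bromide used at once
Reagents that add atoms: phosphorus tribromide BrP(Br)Br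
Why: PBr3 converts the benzylic alcohol into the bromide by nucleophilic displacement of a bromophosphite, and low temperature with a pyridine buffer is meant to keep this very ionisable bromide from self-condensing.

Step 6
Reactants: 8 cyclohexane-1,3-dione
Product: 9 3-(propan-2-yloxy)cyclohex-2-en-1-one
Conditions: i-PrOH, TsOH·H2O (cat.), toluene, reflux (Dean–Stark)
Reagents that add atoms: propan-2-ol CC(C)O
Why: Acid-catalysed enol etherification of the 1,3-diketone with azeotropic removal of water gives the vinylogous ester.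

Step 7
Reactants: 9 3-(propan-2-yloxy)cyclohex-2-en-1-one; 7 1,3-bis(benzyloxy)-2-(bromomethyl)-5-methoxy-4-methylbenzene
Product: 11 6-{[2,6-bis(benzyloxy)-4-methoxy-3-methylphenyl]methyl}-3-(propan-2-yloxy)cyclohex-2-en-1-one (racemic), via lithium dienolate 10 (not isolated)
Conditions: LiN(i-Pr)2, THF, −78 °C; then 7, −78 → 0 °C
Reagents that add atoms: none
Why: Kinetic deprotonation of the vinylogous ester at C6 and C-alkylation of the cross-conjugated lithium dienolate with the reactive benzylic bromide (Stork–Danheiser-type α′-alkylation) should form the C6–CH2 bond; the new stereocentre is racemic and is lost in step 8.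

Step 8
Reactants: 11 6-{[2,6-bis(benzyloxy)-4-methoxy-3-methylphenyl]methyl}-3-(propan-2-yloxy)cyclohex-2-en-1-one
Product: 13 {[2-{[2,6-bis(benzyloxy)-4-methoxy-3-methylphenyl]methyl}-5-(propan-2-yloxy)cyclohexa-1,5-dien-1-yl]oxy}trimethylsilane, via substituted lithium dienolate 12 (not isolated)
Conditions: LiN(i-Pr)2, THF, −78 °C; then Me3SiCl, Et3N, −78 → 0 °C; pentane, filtration
Reagents that add atoms: chlorotrimethylsilane C[Si](C)(C)Cl
Why: A second kinetic α′-deprotonation at C6 and O-silylation of the enolate (silyl dienol ether formation) should give the cross-conjugated 2-siloxy diene, since γ-deprotonation is the thermodynamic and not the kinetic pathway for 3-alkoxy enones.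

Step 9
Reactants: 14 2-chloro-1,1-dimethoxyethane; 15 3-methylbutanal
Product: 17 1-methoxy-5-methylhex-1-yn-3-ol (racemic), via lithium methoxyacetylide 16 (not isolated)
Conditions: Et2NH, n-BuLi (3 equiv), THF, 0 °C; then 15, −78 → −20 °C; aq. NaHCO3
Reagents that add atoms: none
Why: Three equivalents of LiNEt2 should take the chloroacetal through loss of methanol and HCl to lithium methoxyacetylide, which adds to the aldehyde carbonyl (acetylide 1,2-addition) to give the racemic propargylic alcohol.

Step 10
Reactants: 17 1-methoxy-5-methylhex-1-yn-3-ol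
Product: 18 1-methoxy-5-methylhex-1-yn-3-one
Conditions: MnO2 (activated, excess), CH2Cl2, rt
Reagents that add atoms: none
Why: Activated MnO2 oxidises the propargylic alcohol to the ynone under neutral conditions, which avoids acid-induced Meyer–Schuster rearrangement of the ynol ether carbinol.

Step 11
Reactants: 13 {[2-{[2,6-bis(benzyloxy)-4-methoxy-3-methylphenyl]methyl}-5-(propan-2-yloxy)cyclohexa-1,5-dien-1-yl]oxy}trimethylsilane; 18 1-methoxy-5-methylhex-1-yn-3-one
Product: 20 1-[3-{[2,6-bis(benzyloxy)-4-methoxy-3-methylphenyl]methyl}-2-methoxy-6-(propan-2-yloxy)-4-(trimethylsilyloxy)phenyl]-3-methylbutan-1-one, via bicyclo[2.2.2]octadiene adduct 19 (not isolated)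
Conditions: 18 (2.5 equiv), BHT (cat.), o-xylene, sealed tube, 110 °C then 145 °C; evaporation
Reagents that add atoms: none
Why: Proposed new method: the silyl enol ether carbon of 13 (the benzyl-bearing diene terminus, made nucleophilic by the siloxy group and by the vinylogous isopropoxy donor) should attack the methoxy-bearing β-carbon of ynone 18, and the α-carbon of the resulting allenolate-like unit then bonds to the isopropoxy-bearing terminus, a concerted but strongly asynchronous (or stepwise) intermolecular (4+2) cycloaddition that gives bicyclo[2.2.2]octa-2,5-diene 19; on further heating 19 ejects its CH2–CH2 bridge as ethene by a retro-(4+2) reaction and the six remaining carbons are ring B. The closest known reaction type is the Alder–Rickert reaction of 1-alkoxy-3-siloxycyclohexa-1,3-dienes and of 4-alkyl-1,3-bis(siloxy)cyclohexa-1,3-dienes with acetylenic esters and ketones such as dimethyl acetylenedicarboxylate or but-3-yn-2-one; what is new is a push–pull 3-alkoxy ynone as the 2π partner. Ring B is thus closed by intermolecular cycloaddition followed by cycloreversion and not by cyclisation of a chain. No stereocentre survives, because the two bridgeheads of 19 are fixed relative to each other by the bicycle and become sp2 carbons when ethene leaves. The step needs head-to-tail regioselectivity, which the match of the largest HOMO coefficient (siloxy-activated terminus) with the largest LUMO coefficient (β-carbon of the ynone) should secure, so that the ketone ends between the two ether oxygens.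

Step 12
Reactants: 20 1-[3-{[2,6-bis(benzyloxy)-4-methoxy-3-methylphenyl]methyl}-2-methoxy-6-(propan-2-yloxy)-4-(trimethylsilyloxy)phenyl]-3-methylbutan-1-one
Product: 21 1-[3-{[2,6-bis(benzyloxy)-4-methoxy-3-methylphenyl]methyl}-2,4-dihydroxy-6-(propan-2-yloxy)phenyl]-3-methylbutan-1-one
Conditions: MgI2·OEt2, toluene, 80 °C; then 1 M HCl, THF, rt
Reagents that add atoms: none
Why: MgI2 chelates the ketone oxygen and the ortho methoxy oxygen and iodide then attacks the methyl group (chelation-controlled ortho-demethylation), whereas the secondary isopropyl ether and the carbonyl-free ring A ethers should be left, and the acidic work-up hydrolyses the aryl silyl ether.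

Step 13
Reactants: 21 1-[3-{[2,6-bis(benzyloxy)-4-methoxy-3-methylphenyl]methyl}-2,4-dihydroxy-6-(propan-2-yloxy)phenyl]-3-methylbutan-1-one
Product: 22 1-{3-[(2,6-dihydroxy-4-methoxy-3-methylphenyl)methyl]-2,4,6-trihydroxyphenyl}-3-methylbutan-1-one
Conditions: BCl3, C6HMe5, CH2Cl2, −78 → 0 °C; then MeOH
Reagents that add atoms: none
Why: BCl3 with pentamethylbenzene as cation scavenger cleaves the two benzyl ethers and the isopropyl ether by cationic dealkylation (Lewis acid ether cleavage), which needs no free carbonyl neighbour, while the ring A methyl ether, not ortho to a carbonyl group, should not be touched.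

Step 14
Reactants: 22 1-{3-[(2,6-dihydroxy-4-methoxy-3-methylphenyl)methyl]-2,4,6-trihydroxyphenyl}-3-methylbutan-1-one
Product: 23 1-[2,4-dihydroxy-6-methoxy-5-methyl-3-{[2,4,6-trihydroxy-3-(3-methylbutanoyl)phenyl]methyl}phenyl]-2-methylpropan-1-one
Conditions: i-PrCOCl (1.2 equiv), AlCl3, PhNO2–CH2Cl2, 0 °C → rt; then aq. HCl
Reagents that add atoms: 2-methylpropanoyl chloride CC(C)C(Cl)=O
Why: Friedel–Crafts acylation should go to the single free position of ring A, which carries no acyl group and is far more nucleophilic than the free position of ring B, whose aryl ketone is tied up as an aluminium chelate.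

Step 15
Reactants: 23 1-[2,4-dihydroxy-6-methoxy-5-methyl-3-{[2,4,6-trihydroxy-3-(3-methylbutanoyl)phenyl]methyl}phenyl]-2-methylpropan-1-one
Product: 25 robustaol A, via ring B iminium chloride 24 (not isolated)
Conditions: POCl3, DMF, EtOAc, 0 °C → rt; then H2O, 40 °C
Reagents that add atoms: N,N-dimethylformamide CN(C)C=O; water O
Why: Vilsmeier–Haack formylation can only take the one remaining aromatic C–H, C3′ of ring B between two hydroxyls, as in known formylations of acylphloroglucinols, and hydrolysis of the iminium salt gives the aldehyde.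

**Compound list**

1 | 2-methylbenzene-1,3,5-triol | Cc1c(O)cc(O)cc1O | starting material
2 | N-methyl-N-[(2,4,6-trihydroxy-3-methylphenyl)methylidene]methanaminium chloride | C[N+](C)=Cc1c(O)cc(O)c(C)c1O.[Cl-] | intermediate
3 | 2,4,6-trihydroxy-3-methylbenzaldehyde | Cc1c(O)cc(O)c(C=O)c1O | intermediate
4 | 2,6-dihydroxy-4-methoxy-3-methylbenzaldehyde | COc1cc(O)c(C=O)c(O)c1C | intermediate
5 | 2,6-bis(benzyloxy)-4-methoxy-3-methylbenzaldehyde | COc1cc(OCc2ccccc2)c(C=O)c(OCc2ccccc2)c1C | intermediate
6 | [2,6-bis(benzyloxy)-4-methoxy-3-methylphenyl]methanol | COc1cc(OCc2ccccc2)c(CO)c(OCc2ccccc2)c1C | intermediate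
7 | 1,3-bis(benzyloxy)-2-(bromomethyl)-5-methoxy-4-methylbenzene | COc1cc(OCc2ccccc2)c(CBr)c(OCc2ccccc2)c1C | intermediate
8 | cyclohexane-1,3-dione | O=C1CCCC(=O)C1 | starting material
9 | 3-(propan-2-yloxy)cyclohex-2-en-1-one | CC(C)OC1=CC(=O)CCC1 | intermediate
10 | lithium 5-(propan-2-yloxy)cyclohexa-1,5-dien-1-olate | [Li]OC1=CCCC(OC(C)C)=C1 | intermediate
11 | 6-{[2,6-bis(benzyloxy)-4-methoxy-3-methylphenyl]methyl}-3-(propan-2-yloxy)cyclohex-2-en-1-one (racemic) | CC(C)OC1=CC(=O)C(Cc2c(OCc3ccccc3)cc(OC)c(C)c2OCc2ccccc2)CC1 | intermediate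
12 | lithium 2-{[2,6-bis(benzyloxy)-4-methoxy-3-methylphenyl]methyl}-5-(propan-2-yloxy)cyclohexa-1,5-dien-1-olate | [Li]OC1=C(Cc2c(OCc3ccccc3)cc(OC)c(C)c2OCc2ccccc2)CCC(OC(C)C)=C1 | intermediate
13 | {[2-{[2,6-bis(benzyloxy)-4-methoxy-3-methylphenyl]methyl}-5-(propan-2-yloxy)cyclohexa-1,5-dien-1-yl]oxy}trimethylsilane | CC(C)OC1=CC(O[Si](C)(C)C)=C(Cc2c(OCc3ccccc3)cc(OC)c(C)c2OCc2ccccc2)CC1 | intermediate
14 | 2-chloro-1,1-dimethoxyethane | COC(CCl)OC | starting material
15 | 3-methylbutanal | CC(C)CC=O | starting material
16 | lithium methoxyacetylide (methoxyethynyllithium) | [Li]C#COC | intermediate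
17 | 1-methoxy-5-methylhex-1-yn-3-ol (racemic) | COC#CC(O)CC(C)C | intermediate
18 | 1-methoxy-5-methylhex-1-yn-3-one | COC#CC(=O)CC(C)C | intermediate
19 | 1-[4-{[2,6-bis(benzyloxy)-4-methoxy-3-methylphenyl]methyl}-3-methoxy-1-(propan-2-yloxy)-5-(trimethylsilyloxy)bicyclo[2.2.2]octa-2,5-dien-2-yl]-3-methylbutan-1-one (racemic; relative configuration of the bridgeheads fixed by the bicycle) | CC(C)OC12CCC(Cc3c(OCc4ccccc4)cc(OC)c(C)c3OCc3ccccc3)(C(OC)=C1C(=O)CC(C)C)C(O[Si](C)(C)C)=C2 | intermediate
20 | 1-[3-{[2,6-bis(benzyloxy)-4-methoxy-3-methylphenyl]methyl}-2-methoxy-6-(propan-2-yloxy)-4-(trimethylsilyloxy)phenyl]-3-methylbutan-1-one | CC(C)Oc1cc(O[Si](C)(C)C)c(Cc2c(OCc3ccccc3)cc(OC)c(C)c2OCc2ccccc2)c(OC)c1C(=O)CC(C)C | intermediate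
21 | 1-[3-{[2,6-bis(benzyloxy)-4-methoxy-3-methylphenyl]methyl}-2,4-dihydroxy-6-(propan-2-yloxy)phenyl]-3-methylbutan-1-one | CC(C)Oc1cc(O)c(Cc2c(OCc3ccccc3)cc(OC)c(C)c2OCc2ccccc2)c(O)c1C(=O)CC(C)C | intermediate
22 | 1-{3-[(2,6-dihydroxy-4-methoxy-3-methylphenyl)methyl]-2,4,6-trihydroxyphenyl}-3-methylbutan-1-one | COc1cc(O)c(Cc2c(O)cc(O)c(C(=O)CC(C)C)c2O)c(O)c1C | intermediate
23 | 1-[2,4-dihydroxy-6-methoxy-5-methyl-3-{[2,4,6-trihydroxy-3-(3-methylbutanoyl)phenyl]methyl}phenyl]-2-methylpropan-1-one | COc1c(C)c(O)c(Cc2c(O)cc(O)c(C(=O)CC(C)C)c2O)c(O)c1C(=O)C(C)C | intermediate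
24 | N,N-dimethyliminium chloride of 25 (ring B C3′ carries CH=N+Me2 in place of CHO) | COc1c(C)c(O)c(Cc2c(O)c(C=[N+](C)C)c(O)c(C(=O)CC(C)C)c2O)c(O)c1C(=O)C(C)C.[Cl-] | intermediate
25 | robustaol A, 3-{[2,6-dihydroxy-4-methoxy-3-methyl-5-(2-methylpropanoyl)phenyl]methyl}-2,4,6-trihydroxy-5-(3-methylbutanoyl)benzaldehyde | COc1c(C)c(O)c(Cc2c(O)c(C=O)c(O)c(C(=O)CC(C)C)c2O)c(O)c1C(=O)C(C)C | target

**Step count and risks**

Total step count: 15. Longest linear sequence: 12 steps (steps 1–5, 7, 8, 11–15).

Steps most likely to fail: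

1. Step 11 (the proposed new method). The push–pull ynone may be too weak a 2π partner for the hindered, tetrasubstituted diene terminus, so that oligomerisation of the ynone or hydrogen shift and desilylation of the diene outrun the cycloaddition. The fallback uses known Friedel–Crafts chemistry; it sets out from alcohol 6 and comes back to the route at 22. Phloroglucinol is acylated with 3-methylbutanoyl chloride (AlCl3, PhNO2) to 3-methyl-1-(2,4,6-trihydroxyphenyl)butan-1-one F1. An excess of this ketone is then benzylated at one of its two equivalent free ring positions by 6 under acid catalysis (TsOH·H2O, 1,4-dioxane, rt; alkylation through the stabilised benzylic cation) to give 1-[3-{[2,6-bis(benzyloxy)-4-methoxy-3-methylphenyl]methyl}-2,4,6-trihydroxyphenyl]-3-methylbutan-1-one F2. Hydrogenolysis (H2, 10% Pd/C, EtOAc–MeOH) removes both benzyl ethers and gives 22.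

2. Step 7 (with the bromide made in step 5). Ionisation of the very electron-rich benzylic bromide and Friedel–Crafts self-condensation at its free ring position may compete with C-alkylation of the enolate. The fallback sets out from aldehyde 5 and enone 9 and comes back at 11. Dienolate 10 (from 9 and LiN(i-Pr)2, THF, −78 °C) is added to 5 to give the aldol 6-{[2,6-bis(benzyloxy)-4-methoxy-3-methylphenyl](hydroxy)methyl}-3-(propan-2-yloxy)cyclohex-2-en-1-one F3 (racemic, mixture of diastereomers). Mesylation and elimination (MsCl, Et3N, then DBU) give (6E)-6-{[2,6-bis(benzyloxy)-4-methoxy-3-methylphenyl]methylidene}-3-(propan-2-yloxy)cyclohex-2-en-1-one F4. Conjugate reduction of the exocyclic enone with [(Ph3P)CuH]6 in wet toluene, which leaves the vinylogous ester alone, gives 11.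

3. Step 14. O-acylation of the phenols, a second acylation at C3′ of ring B, aluminium-assisted loss of the ring A methyl ether next to the new ketone, or acid-induced cleavage of the diarylmethane may lower the selectivity. The fallback sets out from 22 and comes back at 23. A Houben–Hoesch reaction with 2-methylpropanenitrile (ZnCl2, HCl gas, Et2O, 0 °C) cannot O-acylate and stops after one acylation of the more electron-rich ring. It gives 1-[2,4-dihydroxy-6-methoxy-5-methyl-3-{[2,4,6-trihydroxy-3-(3-methylbutanoyl)phenyl]methyl}phenyl]-2-methylpropan-1-iminium chloride F5, which hot water hydrolyses to 23.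

**Further compounds**

F1 | step 11 | 3-methyl-1-(2,4,6-trihydroxyphenyl)butan-1-one | CC(C)CC(=O)c1c(O)cc(O)cc1O
F2 | step 11 | 1-[3-{[2,6-bis(benzyloxy)-4-methoxy-3-methylphenyl]methyl}-2,4,6-trihydroxyphenyl]-3-methylbutan-1-one | CC(C)CC(=O)c1c(O)cc(O)c(Cc2c(OCc3ccccc3)cc(OC)c(C)c2OCc2ccccc2)c1O
F3 | step 7 | 6-{[2,6-bis(benzyloxy)-4-methoxy-3-methylphenyl](hydroxy)methyl}-3-(propan-2-yloxy)cyclohex-2-en-1-one (racemic, mixture of diastereomers) | CC(C)OC1=CC(=O)C(C(O)c2c(OCc3ccccc3)cc(OC)c(C)c2OCc2ccccc2)CC1
F4 | step 7 | (6E)-6-{[2,6-bis(benzyloxy)-4-methoxy-3-methylphenyl]methylidene}-3-(propan-2-yloxy)cyclohex-2-en-1-one | CC(C)OC1=CC(=O)/C(=C/c2c(OCc3ccccc3)cc(OC)c(C)c2OCc2ccccc2)CC1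
F5 | step 14 | 1-[2,4-dihydroxy-6-methoxy-5-methyl-3-{[2,4,6-trihydroxy-3-(3-methylbutanoyl)phenyl]methyl}phenyl]-2-methylpropan-1-iminium chloride | COc1c(C)c(O)c(Cc2c(O)cc(O)c(C(=O)CC(C)C)c2O)c(O)c1C(=[NH2+])C(C)C.[Cl-]
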